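Readings and results were computed with made-up constants; the scatter is artificial.

1. Is dusk's extra incoming ligand worth charging, or does dawn's smaller charge give as much complex with one exchanged by the end?

| setting | blue | amber | grey | autumn | dawn | dusk |
|---|---|---|---|---|---|---|
| starting complex | 1 M | 1 M | 1 M | 1.0 M | 1.0 M | 1.0 M |
| incoming ligand | 0.59 M | 1.2 M | 2.2 M | 0.500 M | 2.00 M | 2.50 M |
| capture agent | 0.020 M | 0.020 M | 0.020 M | 0.0200 M | 0.0200 M | 0.0200 M |
| scavenger | 0.80 M (fed, over 8.0 min) | 0.80 M (fed, over 8.0 min) | 0.80 M (fed, over 8.0 min) | 0.800 M (fed, over 8.0 min) | 0.800 M (fed, over 8.0 min) | 0.800 M (fed, over 8.0 min) |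
| remark | run made earlier | run made earlier | run made earlier |  |  |  |
| time |  |  |  | 1.5 h | 1.5 h | 1.5 h |

| run | time / min | complex with one exchanged / % | complex with two exchanged / % | starting complex / % |
|---|---|---|---|---|
| blue | 6.00 | 10.7 | 0 | 90.0 |
| blue | 15.0 | 18.3 | 0.5 | 79.3 |
| blue | 30.0 | 28.8 | 2.5 | 69.2 |
| blue | 50.0 | 35.5 | 3.2 | 61.4 |
| amber | 4.00 | 13.1 | 0.9 | 86.2 |
| amber | 8.00 | 22.7 | 0.6 | 77.3 |
| amber | 20.0 | 38.1 | 4.7 | 56.3 |
| amber | 50.0 | 52.4 | 14.2 | 34.5 |
| grey | 6.00 | 28.7 | 2.4 | 69.3 |
| grey | 15.0 | 46.8 | 10.2 | 43.0 |
| grey | 30.0 | 56.3 | 21.6 | 21.7 |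
| grey | 50.0 | 60.7 | 25.6 | 11.9 |

(scatter of a reading: 0.5 percentage points)



- amount of complex with one exchanged at the end, in percent of the starting complex charged, for each flask in turn (autumn, dawn, dusk)

2. If the scavenger takes up leaving ligand one for one, its charge marks a line in each flask. This is the scavenger ceiling, the exchanges per starting complex charged that the scavenger can absorb at one leaving ligand each: 80.0%. Exchanges are counted as the complex with one exchanged plus twice the complex with two exchanged.

3. The grey run stood at 67.2% after 15.0 min, at 99.5% after 30.0 min and at 112% after 50.0 min. It therefore crossed the ceiling between the first two of these readings. Its exchanges gained 32 percentage points over the first interval and 13 points over the longer second one, a slower pace.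

4. Autumn's incoming ligand allows exchanges of 50.0%, less than the ceiling, so incoming ligand is the limiting reagent in autumn. Dawn's 2.00 M and dusk's 2.50 M are each more than the scavenger charge of 0.800 M, so both flasks can pass the ceiling. My own reckoning gives no percentage, only this sorting, so the choice is a rule of thrift: dawn's charge stands unless dusk promises clearly more.

5. The forecast gives 36%, 70% and 70%, reading that “the scavenger seems to remove released ligand one-for-one”. On these figures dusk offers no gain, and dawn's charge stays.

6. The flasks give 35.9% in autumn, 70.2% in dawn and 69.6% in dusk.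

    starting complex + incoming ligand ⇌ leaving ligand + complex with one exchanged (K = 47.0, k = 0.0314 M⁻¹ min⁻¹)
    complex with one exchanged + incoming ligand ⇌ leaving ligand + complex with two exchanged (K = 0.130, k = 0.0126 M⁻¹ min⁻¹)
    complex with one exchanged + capture agent → trapped intermediate (k = 0.0134 M⁻¹ min⁻¹)
    leaving ligand + starting complex ⇌ idle adduct, settled at all times (K = 0.391 M⁻¹)
    scavenger + leaving ligand → scavenged by-product (k = 7.26 M⁻¹ min⁻¹)

Dusk holds less complex with one exchanged than dawn, while its complex with two exchanged stands at 26.7% against 22.7% in dawn. In dawn, with scavenger at 0%, the incoming ligand spent less the ceiling's 0.800 M comes to 0.365 M, and leaving ligand stands at 0.358 M. In dusk, with scavenger at 0%, the same subtraction comes to 0.440 M, and leaving ligand stands at 0.437 M.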